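**Strategy.** The 2,3-dihydrobenzofuran ring (O1, C2, C3, C3a, C7a) with its C3 hydroxymethyl carbon is read as a flavanone whose C4 has been pushed out of the ring. In a (2S)-chroman-4-one the six-membered ring O1–C2–C3–C4–C4a–C8a contracts when iodine(III) at C3 triggers a 1,2-shift of the A-ring carbon C4a from C4 to C3. One operation forms the five-membered ring, the C3–C3a bond, the trans C2/C3 relationship and the ester that becomes the CH2OH group. The precursor, a 6-bromo-8-methoxyflavanone with a pivalate-masked syringyl ring, comes from asymmetric conjugate arylation of a chromone; Heck coupling and one global DIBAL-H reduction finish the route.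

Key step: step 6

Assumption: the (R)-configured pyridine–oxazoline ligand is taken to deliver the (2S)-flavanone (mirror image of the (S)-ligand/(2R)-product pairing); the sense of induction should be confirmed by CD on the first batch, and the antipodal ligand used if it is reversed.

**Step 1**
Reactants: 1 1-(2-hydroxy-3-methoxyphenyl)ethan-1-one
Product: 2 1-(5-bromo-2-hydroxy-3-methoxyphenyl)ethan-1-one
Conditions: NBS (1.05 equiv), MeCN, 0 °C to rt
Reagents that add atoms: N-bromosuccinimide, O=C1CCC(=O)N1Br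
Why: Electrophilic aromatic bromination should go para to the phenolic OH (C5), the only open position activated by the strongest donor, faster than α-bromination of the ketone.

**Step 2**
Reactants: 2 1-(5-bromo-2-hydroxy-3-methoxyphenyl)ethan-1-one
Product: 4 6-bromo-8-methoxy-4H-chromen-4-one, via enaminone 3 (not isolated)
Conditions: Me2NCH(OMe)2, toluene, 100 °C; then conc. HCl, CH2Cl2, 40 °C
Reagents that add atoms: N,N-dimethylformamide dimethyl acetal, COC(OC)N(C)C
Why: Condensation of the methyl ketone with the amide acetal gives the enaminone, and acid-promoted intramolecular oxa-Michael addition with loss of dimethylamine closes the chromone (enaminone chromone synthesis).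

**Step 3**
Reactants: 5 2,6-dimethoxy-4-(4,4,5,5-tetramethyl-1,3,2-dioxaborolan-2-yl)phenol
Product: 6 2,6-dimethoxy-4-(4,4,5,5-tetramethyl-1,3,2-dioxaborolan-2-yl)phenyl 2,2-dimethylpropanoate
Conditions: PivCl, Et3N, DMAP (cat.), CH2Cl2, 0 °C to rt
Reagents that add atoms: pivaloyl chloride, CC(C)(C)C(Cl)=O
Why: DMAP-catalysed O-acylation of the phenol installs an acid-stable, electron-withdrawing mask that later falls off in the final hydride reduction.

**Step 4**
Reactants: 6 2,6-dimethoxy-4-(4,4,5,5-tetramethyl-1,3,2-dioxaborolan-2-yl)phenyl 2,2-dimethylpropanoate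
Product: 7 [4-(2,2-dimethylpropanoyloxy)-3,5-dimethoxyphenyl]boronic acid
Conditions: NaIO4, NH4OAc, acetone/H2O (1:1), rt
Reagents that add atoms: water, O
Why: Hydrolysis of the pinacol boronate is driven to completion by periodate glycol cleavage of the released pinacol, and the protected phenol is inert to periodate.

**Step 5**
Reactants: 4 6-bromo-8-methoxy-4H-chromen-4-one; 7 [4-(2,2-dimethylpropanoyloxy)-3,5-dimethoxyphenyl]boronic acid
Product: 8 4-[(2S)-6-bromo-8-methoxy-4-oxochroman-2-yl]-2,6-dimethoxyphenyl 2,2-dimethylpropanoate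
Conditions: Pd(OCOCF3)2 (5 mol%), (R)-t-BuPyOx (6 mol%), NH4PF6 (30 mol%), H2O (5 equiv), ClCH2CH2Cl, 60 °C
Reagents that add atoms: none
Why: Pd(II)-catalysed asymmetric conjugate addition of an arylboronic acid to a chromone (transmetalation, enantioface-selective insertion of C2=C3 into Ar–Pd, protonolysis of the Pd enolate) should set C2 as S under ligand control, and the base-free medium protects the pivalate and the flavanone from ring-opening.

**Step 6**
Reactants: 8 4-[(2S)-6-bromo-8-methoxy-4-oxochroman-2-yl]-2,6-dimethoxyphenyl 2,2-dimethylpropanoate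
Product: 12 methyl (2S,3S)-5-bromo-2-[4-(2,2-dimethylpropanoyloxy)-3,5-dimethoxyphenyl]-7-methoxy-2,3-dihydro-1-benzofuran-3-carboxylate, via enol ether 9 (not isolated), via λ3-iodane 10 (not isolated), via orthoester 11 (not isolated)
Conditions: PhI(OAc)2 (1.2 equiv), conc. H2SO4 (cat.), HC(OMe)3, rt; aq. NaHCO3
Reagents that add atoms: trimethyl orthoformate, COC(OC)OC; water, O
Why: In HC(OMe)3/H+ the ketone becomes the 4-methoxy enol ether 9, PhI(OAc)+ adds to C3 on the face anti to the C2 aryl group with methanol capping C4 to give λ3-iodane 10, and the A-ring carbon C4a, antiperiplanar to the C3–I bond, migrates from C4 to C3 with loss of PhI, the dimethoxycarbenium ion being trapped as orthoester 11 and hydrolysed to the methyl ester on work-up. The closest known reaction type is the iodine(III)- or thallium(III)-mediated oxidative 1,2-aryl migration of aryl ketones to α-aryl esters, which on flavanones is a known ring contraction to trans-2-aryl-2,3-dihydrobenzofuran-3-carboxylates. The five-membered ring is closed by the 1,2-shift itself (C3–C3a bond formation concerted with C–I cleavage through a phenonium-like bridged transition state), not by a separate cyclization. C2 is untouched and keeps its spatial arrangement, and C3 is set by substrate control: anti iodination followed by inversion at C3 places the carboxyl carbon trans to the aryl group (2S,3S). The step needs A-ring migration to beat C2-aryl migration (isoflavone) and dehydrogenation (flavone): the ring oxygen ortho to C4a raises the migratory aptitude of the A ring, the pivalate lowers that of the syringyl ring and keeps the phenol from the oxidant, and the ketal level at C4 blocks simple elimination.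

**Step 7**
Reactants: 12 methyl (2S,3S)-5-bromo-2-[4-(2,2-dimethylpropanoyloxy)-3,5-dimethoxyphenyl]-7-methoxy-2,3-dihydro-1-benzofuran-3-carboxylate; 13 methyl acrylate
Product: 14 methyl (2S,3S)-2-[4-(2,2-dimethylpropanoyloxy)-3,5-dimethoxyphenyl]-7-methoxy-5-[(E)-3-methoxy-3-oxoprop-1-en-1-yl]-2,3-dihydro-1-benzofuran-3-carboxylate
Conditions: Pd2(dba)3 (2 mol%), [(t-Bu)3PH]BF4 (8 mol%), Cy2NMe (1.2 equiv), 1,4-dioxane, 50 °C
Reagents that add atoms: none
Why: Mizoroki–Heck coupling of the unhindered aryl bromide with the acrylate gives the E-enoate by syn insertion and syn β-hydride elimination, and the bulky electron-rich phosphine allows a low temperature and a hindered amine base that should leave the acidic C3–H alone.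

**Step 8**
Reactants: 14 methyl (2S,3S)-2-[4-(2,2-dimethylpropanoyloxy)-3,5-dimethoxyphenyl]-7-methoxy-5-[(E)-3-methoxy-3-oxoprop-1-en-1-yl]-2,3-dihydro-1-benzofuran-3-carboxylate
Product: 15 4-[(2S,3R)-3-(hydroxymethyl)-5-[(E)-3-hydroxyprop-1-en-1-yl]-7-methoxy-2,3-dihydro-1-benzofuran-2-yl]-2,6-dimethoxyphenol
Conditions: DIBAL-H (8 equiv), CH2Cl2, −78 °C to rt; aq. Rochelle salt
Reagents that add atoms: none
Why: DIBAL-H should reduce the saturated ester to CH2OH, the enoate 1,2-selectively to the E-allylic alcohol and the aryl pivalate to the free phenol in one operation, with no stereocentre involved (the C3 descriptor changes from S to R only through CIP priorities).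

**Compound list**

1 | 1-(2-hydroxy-3-methoxyphenyl)ethan-1-one | CC(=O)c1cccc(OC)c1O | starting material
2 | 1-(5-bromo-2-hydroxy-3-methoxyphenyl)ethan-1-one | CC(=O)c1cc(Br)cc(OC)c1O | intermediate
3 | (E)-1-(5-bromo-2-hydroxy-3-methoxyphenyl)-3-(dimethylamino)prop-2-en-1-one (enaminone, not isolated) | CN(C)/C=C/C(=O)c1cc(Br)cc(OC)c1O | intermediate
4 | 6-bromo-8-methoxy-4H-chromen-4-one | COc1cc(Br)cc2c(=O)ccoc12 | intermediate
5 | 2,6-dimethoxy-4-(4,4,5,5-tetramethyl-1,3,2-dioxaborolan-2-yl)phenol | COc1cc(B2OC(C)(C)C(C)(C)O2)cc(OC)c1O | starting material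
6 | 2,6-dimethoxy-4-(4,4,5,5-tetramethyl-1,3,2-dioxaborolan-2-yl)phenyl 2,2-dimethylpropanoate | COc1cc(B2OC(C)(C)C(C)(C)O2)cc(OC)c1OC(=O)C(C)(C)C | intermediate
7 | [4-(2,2-dimethylpropanoyloxy)-3,5-dimethoxyphenyl]boronic acid | COc1cc(B(O)O)cc(OC)c1OC(=O)C(C)(C)C | intermediate
8 | 4-[(2S)-6-bromo-8-methoxy-4-oxochroman-2-yl]-2,6-dimethoxyphenyl 2,2-dimethylpropanoate | O=C1C[C@@H](c2cc(OC)c(OC(=O)C(C)(C)C)c(OC)c2)Oc2c(OC)cc(Br)cc21 | intermediate
9 | 4-[(2S)-6-bromo-4,8-dimethoxy-2H-chromen-2-yl]-2,6-dimethoxyphenyl 2,2-dimethylpropanoate (enol ether, not isolated) | COC1=C[C@@H](c2cc(OC)c(OC(=O)C(C)(C)C)c(OC)c2)Oc2c(OC)cc(Br)cc21 | intermediate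
10 | 4-[(2R,3R)-3-[acetoxy(phenyl)-λ3-iodanyl]-6-bromo-4,4,8-trimethoxychroman-2-yl]-2,6-dimethoxyphenyl 2,2-dimethylpropanoate (iodine trans to the aryl group, not isolated) | COC1(OC)[C@H](I(OC(C)=O)c2ccccc2)[C@@H](c2cc(OC)c(OC(=O)C(C)(C)C)c(OC)c2)Oc2c(OC)cc(Br)cc21 | intermediate
11 | 4-[(2S,3S)-5-bromo-7-methoxy-3-(trimethoxymethyl)-2,3-dihydro-1-benzofuran-2-yl]-2,6-dimethoxyphenyl 2,2-dimethylpropanoate (orthoester, not isolated) | COc1cc([C@H]2Oc3c(OC)cc(Br)cc3[C@@H]2C(OC)(OC)OC)cc(OC)c1OC(=O)C(C)(C)C | intermediate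
12 | methyl (2S,3S)-5-bromo-2-[4-(2,2-dimethylpropanoyloxy)-3,5-dimethoxyphenyl]-7-methoxy-2,3-dihydro-1-benzofuran-3-carboxylate (2,3-trans) | COc1cc([C@H]2Oc3c(OC)cc(Br)cc3[C@@H]2C(=O)OC)cc(OC)c1OC(=O)C(C)(C)C | intermediate
13 | methyl acrylate | C=CC(=O)OC | starting material
14 | methyl (2S,3S)-2-[4-(2,2-dimethylpropanoyloxy)-3,5-dimethoxyphenyl]-7-methoxy-5-[(E)-3-methoxy-3-oxoprop-1-en-1-yl]-2,3-dihydro-1-benzofuran-3-carboxylate | COc1cc([C@H]2Oc3c(OC)cc(/C=C/C(=O)OC)cc3[C@@H]2C(=O)OC)cc(OC)c1OC(=O)C(C)(C)C | intermediate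
15 | 4-[(2S,3R)-3-(hydroxymethyl)-5-[(E)-3-hydroxyprop-1-en-1-yl]-7-methoxy-2,3-dihydro-1-benzofuran-2-yl]-2,6-dimethoxyphenol | COc1cc([C@H]2Oc3c(OC)cc(/C=C/CO)cc3[C@@H]2CO)cc(OC)c1O | target

**Total steps:** 8. **Longest linear sequence:** 6 (steps 1, 2, 5, 6, 7, 8; the boronic acid branch 3, 4, 5, 6, 7, 8 is equally long).

**Steps most likely to fail**

Step 6 (key ring contraction). The risks are migration of the C2 aryl group instead of the A ring (isoflavone pathway), dehydrogenation to the flavone, and over-oxidation of the electron-rich rings by iodine(III). The fallback keeps the ring contraction but replaces the oxidant by a pre-installed leaving group. It sets out from 8: bromination at C3 (PhNMe3Br3, THF, rt) should give 4-[(2R,3R)-3,6-dibromo-8-methoxy-4-oxochroman-2-yl]-2,6-dimethoxyphenyl 2,2-dimethylpropanoate F1, with bromine trans to the aryl group. Ketalisation (HC(OMe)3, MeOH, TsOH cat.) gives 4-[(2R,3R)-3,6-dibromo-4,4,8-trimethoxychroman-2-yl]-2,6-dimethoxyphenyl 2,2-dimethylpropanoate F2. AgBF4 in MeOH then abstracts bromide and triggers the same A-ring 1,2-shift with inversion at C3 (silver-promoted α-halo ketal rearrangement), and aqueous work-up brings the route back at 12.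

Step 5 (asymmetric conjugate arylation). The risks are insufficient enantioface discrimination with this trisubstituted boronic acid, protodeboronation, and catalyst loss by insertion of adventitious Pd(0) into the C–Br bond. The fallback sets C2 by resolution instead of asymmetric C–C bond formation. It sets out from 4 and 7: the addition is run with achiral Pd(OCOCF3)2/2,2'-bipyridine to give racemic 4-(6-bromo-8-methoxy-4-oxochroman-2-yl)-2,6-dimethoxyphenyl 2,2-dimethylpropanoate F3. Kinetic resolution by asymmetric transfer hydrogenation (RuCl(p-cymene)[(R,R)-TsDPEN], HCO2H/Et3N) should reduce the matched (2R)-ketone faster to the cis alcohol 4-[(2R,4R)-6-bromo-4-hydroxy-8-methoxychroman-2-yl]-2,6-dimethoxyphenyl 2,2-dimethylpropanoate F4. The unreacted (2S)-ketone is separated by chromatography, and the route is rejoined at 8.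

Step 7 (Heck coupling). The risk is deprotonation at C3 (benzylic and α to the ester) by the amine base at elevated temperature, leading to epimerization or β-elimination of the ring phenoxide and ring-opening. The fallback inverts the order and couples under base-free conditions. It sets out from 12: DIBAL-H reduction (CH2Cl2, −78 °C to rt) gives 4-[(2S,3R)-5-bromo-3-(hydroxymethyl)-7-methoxy-2,3-dihydro-1-benzofuran-2-yl]-2,6-dimethoxyphenol F5, in which C3–H is no longer acidic. Stille coupling with (E)-3-(tributylstannyl)prop-2-en-1-ol (Pd2(dba)3, P(t-Bu)3, 1,4-dioxane, 80 °C) then installs the side chain at the alcohol oxidation level and arrives directly at 15.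

**Further compounds**

F1 | step 6 | 4-[(2R,3R)-3,6-dibromo-8-methoxy-4-oxochroman-2-yl]-2,6-dimethoxyphenyl 2,2-dimethylpropanoate | O=C1[C@H](Br)[C@@H](c2cc(OC)c(OC(=O)C(C)(C)C)c(OC)c2)Oc2c(OC)cc(Br)cc21
F2 | step 6 | 4-[(2R,3R)-3,6-dibromo-4,4,8-trimethoxychroman-2-yl]-2,6-dimethoxyphenyl 2,2-dimethylpropanoate | COC1(OC)[C@H](Br)[C@@H](c2cc(OC)c(OC(=O)C(C)(C)C)c(OC)c2)Oc2c(OC)cc(Br)cc21
F3 | step 5 | racemic 4-(6-bromo-8-methoxy-4-oxochroman-2-yl)-2,6-dimethoxyphenyl 2,2-dimethylpropanoate | O=C1CC(c2cc(OC)c(OC(=O)C(C)(C)C)c(OC)c2)Oc2c(OC)cc(Br)cc21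
F4 | step 5 | 4-[(2R,4R)-6-bromo-4-hydroxy-8-methoxychroman-2-yl]-2,6-dimethoxyphenyl 2,2-dimethylpropanoate | O[C@@H]1C[C@H](c2cc(OC)c(OC(=O)C(C)(C)C)c(OC)c2)Oc2c(OC)cc(Br)cc21
F5 | step 7 | 4-[(2S,3R)-5-bromo-3-(hydroxymethyl)-7-methoxy-2,3-dihydro-1-benzofuran-2-yl]-2,6-dimethoxyphenol | COc1cc([C@H]2Oc3c(OC)cc(Br)cc3[C@@H]2CO)cc(OC)c1O
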